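**Plan**

1. Locants: ring A is the cycloheptane C1 (tertiary carbinol carrying the chain C2(=O)–C3–C4(OH)–C15), C5 (O-angeloyl), C6 (lactone O), C7, C8, C9, C10 (CH3 = C14); ring B is the lactone O6–C12(=O)–C11(CH3 = C13)–C7–C6.
2. Retrosynthesis: the C5 ester and the C4 silyl ether go last; ring B is cut at C11–C12 and O6–C12 (C12 = CO) to an ethynyl triol; C2–C3 is cut to a sulfone from (S)-propylene oxide; ring A is opened at C8=C9 (metathesis) and C1–C10 (Ireland–Claisen); C7–C11 and C6=C7 are cut back to L-tartrate.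
3. Forward: the C2–C1–C5–C6 chain of dimethyl L-tartrate acetonide is extended to a diene, epoxidised and opened with an alkynylalane; crotyl ester rearrangement and ring-closing metathesis give ring A; the acyl chain is attached; ring B is then closed on ring A, followed by hydrogenation, angeloylation and desilylation.
4. Stereochemistry: C5 comes from L-tartaric acid; C6 and C7 from a catalyst-controlled epoxidation and an invertive epoxide opening; C1 and C10 from a chair Ireland–Claisen transition state anti to the C5 substituent; C4 from (S)-propylene oxide; C11 from hydrogenation on the convex face of the cis-fused bicycle.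
5. Enabling feature: O6 and the two-carbon branch on C7 are cis-vicinal on ring A, so a CO unit bound to O6 reaches C11 of a C7 ethynyl group through a five-membered ring, whereas O5 (trans-1,3) and O1 cannot; the free triol therefore needs no protection.

Key step: step 12

Remark on the chemistry: the but-2-enoate is taken as (2Z) (angelate), as the SMILES encodes; the locants of line 1 are used throughout.

**Step 1**
Reactants: 1 dimethyl (4R,5R)-2,2-dimethyl-1,3-dioxolane-4,5-dicarboxylate; 2 diethyl prop-2-en-1-ylphosphonate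
Product: 4 methyl (4R,5S)-5-[(1E)-buta-1,3-dien-1-yl]-2,2-dimethyl-1,3-dioxolane-4-carboxylate, via aldehyde ester 3 (not isolated)
Conditions: i-Bu2AlH (1.05 equiv), PhMe, −78 °C; then 2/n-BuLi (THF–DMPU, −78 °C), −78 → 20 °C
Reagents that add atoms: none
Why: Partial reduction of one of the two equivalent esters stops at the aluminium hemiacetal, which releases aldehyde 3 as the lithiated allylphosphonate is added, so that a one-pot Horner–Wadsworth–Emmons olefination should give the (E)-diene without isolating or epimerising the α-alkoxy aldehyde; no new stereocenter is formed.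

**Step 2**
Reactants: 4 methyl (4R,5S)-5-[(1E)-buta-1,3-dien-1-yl]-2,2-dimethyl-1,3-dioxolane-4-carboxylate
Product: 5 methyl (4R,5S)-5-[(2R,3S)-3-ethenyloxiran-2-yl]-2,2-dimethyl-1,3-dioxolane-4-carboxylate
Conditions: L-fructose-derived ketone catalyst (ent-Shi ketone, 30 mol %), KHSO5 (as 2KHSO5·KHSO4·K2SO4), K2CO3, Bu4NHSO4, MeCN–CH2(OMe)2–aq. Na2B4O7 buffer, 0 °C
Reagents that add atoms: potassium peroxymonosulfate [K+].[O-]S(=O)(=O)OO
Why: Shi asymmetric epoxidation: the chiral dioxirane should transfer oxygen through a spiro transition state to the trans-disubstituted C6=C7 bond (the terminal C8=C9 bond is a poor substrate), the catalyst enantiomer fixing C6 and, provisionally, C7.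

**Step 3**
Reactants: 5 methyl (4R,5S)-5-[(2R,3S)-3-ethenyloxiran-2-yl]-2,2-dimethyl-1,3-dioxolane-4-carboxylate; 6 ethynyl(trimethyl)silane
Product: 7 methyl (4R,5S)-5-[(1R,2S)-1-hydroxy-2-[(trimethylsilyl)ethynyl]but-3-en-1-yl]-2,2-dimethyl-1,3-dioxolane-4-carboxylate
Conditions: 6, n-BuLi, PhMe, 0 °C; Et2AlCl; then 5, PhMe, −40 → 0 °C
Reagents that add atoms: none
Why: Epoxide opening by an alkynylalane (SN2): the alkynyl group should attack the allylic carbon C7 with inversion, C6 being deactivated by the adjacent dioxolane oxygen, so that the C6 hydroxyl keeps the epoxide configuration and the ethynyl group at C7 ends anti to it (cis on the future ring).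

**Step 4**
Reactants: 7 methyl (4R,5S)-5-[(1R,2S)-1-hydroxy-2-[(trimethylsilyl)ethynyl]but-3-en-1-yl]-2,2-dimethyl-1,3-dioxolane-4-carboxylate; 8 (2E)-but-2-en-1-ol
Product: 9 (2E)-but-2-en-1-yl (4R,5S)-5-[(1R,2S)-1-hydroxy-2-[(trimethylsilyl)ethynyl]but-3-en-1-yl]-2,2-dimethyl-1,3-dioxolane-4-carboxylate
Conditions: 8 (10 equiv), Ti(O-i-Pr)4 (0.2 equiv), PhMe, 90 °C, MeOH distilled off
Reagents that add atoms: none
Why: Titanate-catalysed transesterification exchanges the methyl for the (E)-crotyl ester under neutral conditions that leave the stereocenters, the silylalkyne and the free hydroxyl untouched.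

**Step 5**
Reactants: 9 (2E)-but-2-en-1-yl (4R,5S)-5-[(1R,2S)-1-hydroxy-2-[(trimethylsilyl)ethynyl]but-3-en-1-yl]-2,2-dimethyl-1,3-dioxolane-4-carboxylate
Product: 13 methyl (4S,5S)-4-[(2S)-but-3-en-2-yl]-5-[(1R,2S)-1-hydroxy-2-[(trimethylsilyl)ethynyl]but-3-en-1-yl]-2,2-dimethyl-1,3-dioxolane-4-carboxylate, via ketene acetal 10 (not isolated), via silyl ester 11 (not isolated), via carboxylic acid 12 (not isolated)
Conditions: LiN(i-Pr)2 (3 equiv), Me3SiCl–Et3N, THF, −100 → 20 °C; aq. AcOH; then Me3SiCHN2, MeOH–PhMe, 0 °C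
Reagents that add atoms: chlorotrimethylsilane C[Si](C)(C)Cl (silyl groups of 10 and 11 only); (trimethylsilyl)diazomethane C[Si](C)(C)C=[N+]=[N-]
Why: Ireland–Claisen rearrangement: lithium chelation between the enolate oxygen and ring oxygen O1 should give the Z ketene acetal 10 (trapped at once, which also outruns β-elimination), and a chair transition state on the face anti to the C5 side chain with the crotyl methyl equatorial creates the quaternary C1 and C10 together; hydrolysis and esterification give 13.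

**Step 6**
Reactants: 13 methyl (4S,5S)-4-[(2S)-but-3-en-2-yl]-5-[(1R,2S)-1-hydroxy-2-[(trimethylsilyl)ethynyl]but-3-en-1-yl]-2,2-dimethyl-1,3-dioxolane-4-carboxylate
Product: 14 methyl (3aS,4R,5S,8S,8aS)-4-hydroxy-2,2,8-trimethyl-5-[(trimethylsilyl)ethynyl]-3a,4,5,8-tetrahydro-8aH-cyclohepta[d][1,3]dioxole-8a-carboxylate
Conditions: second-generation Grubbs catalyst RuCl2(=CHPh)(H2IMes)(PCy3) (5 mol %), CH2Cl2 (0.002 M), 40 °C
Reagents that add atoms: none
Why: Ring-closing olefin metathesis of the two vinyl groups, held gauche by the trans-dioxolane, should close ring A with loss of ethene, the silyl-capped alkyne being too hindered for enyne metathesis and the free hydroxyl being tolerated.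

**Step 7**
Reactants: 15 (2S)-2-methyloxirane
Product: 16 (2S)-1-(benzenesulfonyl)propan-2-ol
Conditions: PhSO2Na, AcOH, H2O–EtOH, 70 °C
Reagents that add atoms: sodium benzenesulfinate [Na+].[O-]S(=O)c1ccccc1
Why: SN2 ring opening of the epoxide at its unsubstituted carbon by the sulfinate sulfur gives the β-hydroxy sulfone and leaves the stereocenter (future C4) untouched.

**Step 8**
Reactants: 16 (2S)-1-(benzenesulfonyl)propan-2-ol
Product: 17 {[(2S)-1-(benzenesulfonyl)propan-2-yl]oxy}(tert-butyl)diphenylsilane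
Conditions: t-BuPh2SiCl, imidazole, DMF, 20 °C
Reagents that add atoms: tert-butyl(chloro)diphenylsilane CC(C)(C)[Si](Cl)(c1ccccc1)c1ccccc1
Why: Silylation of the secondary alcohol gives an ether that should survive base, aluminium amalgam and dilute acid and is removed by fluoride at the end (reaction type: silyl ether protection).

**Step 9**
Reactants: 14 methyl (3aS,4R,5S,8S,8aS)-4-hydroxy-2,2,8-trimethyl-5-[(trimethylsilyl)ethynyl]-3a,4,5,8-tetrahydro-8aH-cyclohepta[d][1,3]dioxole-8a-carboxylate; 17 {[(2S)-1-(benzenesulfonyl)propan-2-yl]oxy}(tert-butyl)diphenylsilane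
Product: 18 (3S)-2-(benzenesulfonyl)-3-[tert-butyl(diphenyl)silyloxy]-1-[(3aS,4R,5S,8S,8aS)-4-hydroxy-2,2,8-trimethyl-5-[(trimethylsilyl)ethynyl]-3a,4,5,8-tetrahydro-8aH-cyclohepta[d][1,3]dioxol-8a-yl]butan-1-one (both epimers at the sulfonyl-bearing carbon)
Conditions: 17 (3.2 equiv), n-BuLi (3.1 equiv), THF, −78 °C; then 14, −78 → 0 °C; aq. NH4Cl
Reagents that add atoms: none
Why: Acylation of an α-sulfonyl carbanion by an ester (Claisen-type condensation): excess lithiated 17 first deprotonates the C6 hydroxyl and then adds to the α-alkoxy-activated ester, the β-keto sulfone being protected from over-addition as its enolate; the new C3 center is erased in the next step.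

**Step 10**
Reactants: 18 (3S)-2-(benzenesulfonyl)-3-[tert-butyl(diphenyl)silyloxy]-1-[(3aS,4R,5S,8S,8aS)-4-hydroxy-2,2,8-trimethyl-5-[(trimethylsilyl)ethynyl]-3a,4,5,8-tetrahydro-8aH-cyclohepta[d][1,3]dioxol-8a-yl]butan-1-one
Product: 19 (3S)-3-[tert-butyl(diphenyl)silyloxy]-1-[(3aS,4R,5S,8S,8aS)-4-hydroxy-2,2,8-trimethyl-5-[(trimethylsilyl)ethynyl]-3a,4,5,8-tetrahydro-8aH-cyclohepta[d][1,3]dioxol-8a-yl]butan-1-one
Conditions: Al/Hg (Al foil, HgCl2), THF–H2O (9:1), 20 °C
Reagents that add atoms: none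
Why: Reductive desulfonylation of a β-keto sulfone by electron transfer cleaves the C3–S bond via the enolate, which is protonated, and should not touch the silyl groups, the acetonide or the C1–O bond α to the ketone.

**Step 11**
Reactants: 19 (3S)-3-[tert-butyl(diphenyl)silyloxy]-1-[(3aS,4R,5S,8S,8aS)-4-hydroxy-2,2,8-trimethyl-5-[(trimethylsilyl)ethynyl]-3a,4,5,8-tetrahydro-8aH-cyclohepta[d][1,3]dioxol-8a-yl]butan-1-one
Product: 21 (3S)-3-[tert-butyl(diphenyl)silyloxy]-1-[(1S,2S,3R,4S,7S)-4-ethynyl-1,2,3-trihydroxy-7-methylcyclohept-5-en-1-yl]butan-1-one, via terminal alkyne 20 (not isolated)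
Conditions: K2CO3, MeOH, 20 °C; then 1 M aq. HCl, THF, 20 °C
Reagents that add atoms: none
Why: Protodesilylation of the silylalkyne by methanolysis followed by acid-catalysed hydrolysis of the strained trans-fused acetonide should free the terminal alkyne and the C1/C5 diol while the hindered silyl ether at C4 stays.

**Step 12**
Reactants: 21 (3S)-3-[tert-butyl(diphenyl)silyloxy]-1-[(1S,2S,3R,4S,7S)-4-ethynyl-1,2,3-trihydroxy-7-methylcyclohept-5-en-1-yl]butan-1-one
Product: 24 (3S)-3-[tert-butyl(diphenyl)silyloxy]-1-[(3aS,6S,7S,8S,8aR)-7,8-dihydroxy-6-methyl-3-methylidene-2-oxo-3,3a,6,7,8,8a-hexahydro-2H-cyclohepta[b]furan-7-yl]butan-1-one, via alkoxycarbonylpalladium iodide 22 (not isolated), via vinylpalladium iodide 23 (not isolated)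
Conditions: PdI2 (3 mol %), thiourea (9 mol %), CO (1 atm), acetone, 50 °C
Reagents that add atoms: carbon monoxide [C-]#[O+]
Why: Palladium-catalysed cyclocarbonylation: divalent palladium, CO and the O6 hydroxyl give the alkoxycarbonylpalladium iodide 22 with release of HI; intramolecular syn insertion of the C11≡C13 triple bond into the Pd–C12 bond forms the C11–C12 bond and thereby closes ring B (5-exo-dig) to vinylpalladium 23, whose protonolysis by HI sets free 24 and returns PdI2. The closest known reaction type is the cyclocarbonylation of 3-butyn-1-ols, cis-2-ethynylcycloalkanols included, to α-methylene-γ-butyrolactones. No stereocenter is created because C11 becomes sp2; the cis ring fusion is inherited from C6 and C7 as set in steps 2 and 3. The step needs site selectivity among three free hydroxyls and chemoselectivity for the alkyne: only O6 is cis-vicinal to the ethynyl group so that the five-membered insertion geometry is reachable, whereas O5 is trans-1,3 to it and O1 would have to form a bridged seven-membered ring, and the C8=C9 bond cannot insert without building a bridged bicycle. The ketone, the silyl ether and the tertiary α-ketol should be inert to CO and divalent palladium in the absence of an oxidant.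

**Step 13**
Reactants: 24 (3S)-3-[tert-butyl(diphenyl)silyloxy]-1-[(3aS,6S,7S,8S,8aR)-7,8-dihydroxy-6-methyl-3-methylidene-2-oxo-3,3a,6,7,8,8a-hexahydro-2H-cyclohepta[b]furan-7-yl]butan-1-one
Product: 25 (3S)-3-[tert-butyl(diphenyl)silyloxy]-1-[(3R,3aS,6S,7S,8S,8aR)-7,8-dihydroxy-3,6-dimethyl-2-oxooctahydro-2H-cyclohepta[b]furan-7-yl]butan-1-one
Conditions: H2 (3 atm), RhCl(PPh3)3 (10 mol %), PhH–EtOH, 25 °C
Reagents that add atoms: none
Why: Homogeneous hydrogenation (syn addition of H2 on rhodium): hydrogen should reach the exocyclic C11=C13 bond from the convex face of the cis-fused bicycle (the face of H6 and H7, which also carries the C5 hydroxyl), setting C11 with its methyl cis to C8, while the cis C8=C9 bond is saturated in the same operation without migration of the exocyclic alkene into the ring.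

**Step 14**
Reactants: 25 (3S)-3-[tert-butyl(diphenyl)silyloxy]-1-[(3R,3aS,6S,7S,8S,8aR)-7,8-dihydroxy-3,6-dimethyl-2-oxooctahydro-2H-cyclohepta[b]furan-7-yl]butan-1-one; 26 (2Z)-2-methylbut-2-enoic acid
Product: 28 (3R,3aS,6S,7S,8S,8aR)-7-{(3S)-3-[tert-butyl(diphenyl)silyloxy]butanoyl}-7-hydroxy-3,6-dimethyl-2-oxooctahydro-2H-cyclohepta[b]furan-8-yl (2Z)-2-methylbut-2-enoate, via mixed anhydride 27 (not isolated)
Conditions: 26, 2,4,6-Cl3C6H2COCl, Et3N, PhMe, 20 °C; then 25, PhMe, 75 °C
Reagents that add atoms: 2,4,6-trichlorobenzoyl chloride O=C(Cl)c1c(Cl)cc(Cl)cc1Cl (aroyl group of 27 only)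
Why: Yamaguchi-type esterification through the mixed anhydride without a nucleophilic catalyst should acylate the only reactive hydroxyl (secondary O5; O1 is tertiary, O4 is silylated) and avoid Z to E isomerisation of the angeloyl group and epimerisation at C11.

**Step 15**
Reactants: 28 (3R,3aS,6S,7S,8S,8aR)-7-{(3S)-3-[tert-butyl(diphenyl)silyloxy]butanoyl}-7-hydroxy-3,6-dimethyl-2-oxooctahydro-2H-cyclohepta[b]furan-8-yl (2Z)-2-methylbut-2-enoate
Product: 29 (3R,3aS,6S,7S,8S,8aR)-7-hydroxy-7-[(3S)-3-hydroxybutanoyl]-3,6-dimethyl-2-oxooctahydro-2H-cyclohepta[b]furan-8-yl (2Z)-2-methylbut-2-enoate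
Conditions: HF·pyridine, THF–pyridine, 0 → 20 °C
Reagents that add atoms: none
Why: Silyl ether deprotection by fluoride under buffered, weakly acidic conditions should free O4 without retro-aldol or β-elimination of the β-hydroxy ketone, epimerisation at C11 or isomerisation of the angelate.

**Compound list**

1 | dimethyl (4R,5R)-2,2-dimethyl-1,3-dioxolane-4,5-dicarboxylate | COC(=O)[C@@H]1OC(C)(C)O[C@H]1C(=O)OC | starting material
2 | diethyl prop-2-en-1-ylphosphonate | C=CCP(=O)(OCC)OCC | starting material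
3 | methyl (4R,5R)-5-formyl-2,2-dimethyl-1,3-dioxolane-4-carboxylate | COC(=O)[C@@H]1OC(C)(C)O[C@H]1C=O | intermediate
4 | methyl (4R,5S)-5-[(1E)-buta-1,3-dien-1-yl]-2,2-dimethyl-1,3-dioxolane-4-carboxylate | COC(=O)[C@@H]1OC(C)(C)O[C@H]1/C=C/C=C | intermediate
5 | methyl (4R,5S)-5-[(2R,3S)-3-ethenyloxiran-2-yl]-2,2-dimethyl-1,3-dioxolane-4-carboxylate | COC(=O)[C@@H]1OC(C)(C)O[C@H]1[C@@H]2O[C@H]2C=C | intermediate
6 | ethynyl(trimethyl)silane | C#C[Si](C)(C)C | starting material
7 | methyl (4R,5S)-5-[(1R,2S)-1-hydroxy-2-[(trimethylsilyl)ethynyl]but-3-en-1-yl]-2,2-dimethyl-1,3-dioxolane-4-carboxylate | COC(=O)[C@@H]1OC(C)(C)O[C@H]1[C@H](O)[C@H](C#C[Si](C)(C)C)C=C | intermediate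
8 | (2E)-but-2-en-1-ol | C/C=C/CO | starting material
9 | (2E)-but-2-en-1-yl (4R,5S)-5-[(1R,2S)-1-hydroxy-2-[(trimethylsilyl)ethynyl]but-3-en-1-yl]-2,2-dimethyl-1,3-dioxolane-4-carboxylate | C/C=C/COC(=O)[C@@H]1OC(C)(C)O[C@H]1[C@H](O)[C@H](C#C[Si](C)(C)C)C=C | intermediate
10 | (Z)-trimethylsilyl ketene acetal of 9, O6 silylated (OSiMe3 on C2 syn to ring oxygen O1) | C/C=C/CO/C(O[Si](C)(C)C)=C1/OC(C)(C)O[C@H]1[C@H](O[Si](C)(C)C)[C@H](C#C[Si](C)(C)C)C=C | intermediate
11 | trimethylsilyl ester of 12, O6 silylated | C=C[C@H](C)[C@]1(C(=O)O[Si](C)(C)C)OC(C)(C)O[C@H]1[C@H](O[Si](C)(C)C)[C@H](C#C[Si](C)(C)C)C=C | intermediate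
12 | (4S,5S)-4-[(2S)-but-3-en-2-yl]-5-[(1R,2S)-1-hydroxy-2-[(trimethylsilyl)ethynyl]but-3-en-1-yl]-2,2-dimethyl-1,3-dioxolane-4-carboxylic acid | C=C[C@H](C)[C@]1(C(=O)O)OC(C)(C)O[C@H]1[C@H](O)[C@H](C#C[Si](C)(C)C)C=C | intermediate
13 | methyl (4S,5S)-4-[(2S)-but-3-en-2-yl]-5-[(1R,2S)-1-hydroxy-2-[(trimethylsilyl)ethynyl]but-3-en-1-yl]-2,2-dimethyl-1,3-dioxolane-4-carboxylate | C=C[C@H](C)[C@]1(C(=O)OC)OC(C)(C)O[C@H]1[C@H](O)[C@H](C#C[Si](C)(C)C)C=C | intermediate
14 | methyl (3aS,4R,5S,8S,8aS)-4-hydroxy-2,2,8-trimethyl-5-[(trimethylsilyl)ethynyl]-3a,4,5,8-tetrahydro-8aH-cyclohepta[d][1,3]dioxole-8a-carboxylate | COC(=O)[C@@]12OC(C)(C)O[C@H]1[C@H](O)[C@H](C#C[Si](C)(C)C)C=C[C@@H]2C | intermediate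
15 | (2S)-2-methyloxirane | C[C@H]1CO1 | starting material
16 | (2S)-1-(benzenesulfonyl)propan-2-ol | C[C@H](O)CS(=O)(=O)c1ccccc1 | intermediate
17 | {[(2S)-1-(benzenesulfonyl)propan-2-yl]oxy}(tert-butyl)diphenylsilane | C[C@H](O[Si](c1ccccc1)(c1ccccc1)C(C)(C)C)CS(=O)(=O)c1ccccc1 | intermediate
18 | (3S)-2-(benzenesulfonyl)-3-[tert-butyl(diphenyl)silyloxy]-1-[(3aS,4R,5S,8S,8aS)-4-hydroxy-2,2,8-trimethyl-5-[(trimethylsilyl)ethynyl]-3a,4,5,8-tetrahydro-8aH-cyclohepta[d][1,3]dioxol-8a-yl]butan-1-one (C2 epimers) | C[C@H](O[Si](c1ccccc1)(c1ccccc1)C(C)(C)C)C(S(=O)(=O)c1ccccc1)C(=O)[C@@]12OC(C)(C)O[C@H]1[C@H](O)[C@H](C#C[Si](C)(C)C)C=C[C@@H]2C | intermediate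
19 | (3S)-3-[tert-butyl(diphenyl)silyloxy]-1-[(3aS,4R,5S,8S,8aS)-4-hydroxy-2,2,8-trimethyl-5-[(trimethylsilyl)ethynyl]-3a,4,5,8-tetrahydro-8aH-cyclohepta[d][1,3]dioxol-8a-yl]butan-1-one | C[C@H](O[Si](c1ccccc1)(c1ccccc1)C(C)(C)C)CC(=O)[C@@]12OC(C)(C)O[C@H]1[C@H](O)[C@H](C#C[Si](C)(C)C)C=C[C@@H]2C | intermediate
20 | 5-ethynyl analogue of 19 (C-desilylated) | C[C@H](O[Si](c1ccccc1)(c1ccccc1)C(C)(C)C)CC(=O)[C@@]12OC(C)(C)O[C@H]1[C@H](O)[C@H](C#C)C=C[C@@H]2C | intermediate
21 | (3S)-3-[tert-butyl(diphenyl)silyloxy]-1-[(1S,2S,3R,4S,7S)-4-ethynyl-1,2,3-trihydroxy-7-methylcyclohept-5-en-1-yl]butan-1-one | C[C@H](O[Si](c1ccccc1)(c1ccccc1)C(C)(C)C)CC(=O)[C@@]1(O)[C@@H](O)[C@H](O)[C@H](C#C)C=C[C@@H]1C | intermediate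
22 | O6-(iodopalladio)carbonyl derivative of 21 (thiourea ligands omitted) | C[C@H](O[Si](c1ccccc1)(c1ccccc1)C(C)(C)C)CC(=O)[C@@]1(O)[C@@H](O)[C@H](OC(=O)[Pd]I)[C@H](C#C)C=C[C@@H]1C | intermediate
23 | C13-(iodopalladio) derivative of 24 formed by syn insertion (Pd cis to C12; ligands omitted) | C[C@H](O[Si](c1ccccc1)(c1ccccc1)C(C)(C)C)CC(=O)[C@@]1(O)[C@@H](O)[C@@H]2OC(=O)/C(=C\[Pd]I)[C@@H]2C=C[C@@H]1C | intermediate
24 | (3S)-3-[tert-butyl(diphenyl)silyloxy]-1-[(3aS,6S,7S,8S,8aR)-7,8-dihydroxy-6-methyl-3-methylidene-2-oxo-3,3a,6,7,8,8a-hexahydro-2H-cyclohepta[b]furan-7-yl]butan-1-one | C[C@H](O[Si](c1ccccc1)(c1ccccc1)C(C)(C)C)CC(=O)[C@@]1(O)[C@@H](O)[C@@H]2OC(=O)C(=C)[C@@H]2C=C[C@@H]1C | intermediate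
25 | (3S)-3-[tert-butyl(diphenyl)silyloxy]-1-[(3R,3aS,6S,7S,8S,8aR)-7,8-dihydroxy-3,6-dimethyl-2-oxooctahydro-2H-cyclohepta[b]furan-7-yl]butan-1-one | C[C@H](O[Si](c1ccccc1)(c1ccccc1)C(C)(C)C)CC(=O)[C@@]1(O)[C@@H](O)[C@@H]2OC(=O)[C@H](C)[C@@H]2CC[C@@H]1C | intermediate
26 | (2Z)-2-methylbut-2-enoic acid (angelic acid) | C/C=C(/C)C(=O)O | starting material
27 | (2Z)-2-methylbut-2-enoic 2,4,6-trichlorobenzoic anhydride | C/C=C(/C)C(=O)OC(=O)c1c(Cl)cc(Cl)cc1Cl | intermediate
28 | (3R,3aS,6S,7S,8S,8aR)-7-{(3S)-3-[tert-butyl(diphenyl)silyloxy]butanoyl}-7-hydroxy-3,6-dimethyl-2-oxooctahydro-2H-cyclohepta[b]furan-8-yl (2Z)-2-methylbut-2-enoate | C/C=C(/C)C(=O)O[C@H]1[C@@H]2OC(=O)[C@H](C)[C@@H]2CC[C@H](C)[C@@]1(O)C(=O)C[C@H](C)O[Si](c1ccccc1)(c1ccccc1)C(C)(C)C | intermediate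
29 | (3R,3aS,6S,7S,8S,8aR)-7-hydroxy-7-[(3S)-3-hydroxybutanoyl]-3,6-dimethyl-2-oxooctahydro-2H-cyclohepta[b]furan-8-yl (2Z)-2-methylbut-2-enoate | C/C=C(/C)C(=O)O[C@H]1[C@@H]2OC(=O)[C@H](C)[C@@H]2CC[C@H](C)[C@@]1(O)C(=O)C[C@H](C)O | target

**Step count and risks**

Total number of steps: 15. Longest linear sequence: 13 steps (steps 1–6, then 9–15).

Steps most likely to fail:

1. Step 5 (Ireland–Claisen). The dioxolane ester enolate may fragment by β-elimination before it is silylated, or a competing boat transition state or loss of ketene acetal geometry may erode control at C10.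

2. Step 9 (acylation of the sulfone anion). Addition of the branched α-sulfonyl carbanion to the ester next to the quaternary C1 may be too slow, so that proton transfer wins and the ester is recovered. The fallback sets out from 12 (isolated after the aqueous stage of step 5) and comes back at 19. MeLi (4 equiv, THF, 0 °C) converts the carboxylate into the acyclic methyl ketone F1. Ring-closing metathesis with the second-generation Grubbs catalyst gives the bicyclic methyl ketone F2. A boron aldol reaction (the enantiomer of (Ipc)2BCl that favours the (S)-carbinol, Et3N, then acetaldehyde, −78 °C) gives the β-hydroxy ketone F3, and selective silylation of the less hindered O4 (t-BuPh2SiCl, imidazole) gives 19.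

3. Step 14 (angeloylation). Acylation of the hindered O5 next to the quaternary C1 may be sluggish, and prolonged heating may isomerise the angeloyl unit from Z to E. The fallback sets out from 25 and comes back at 28. O5 is acylated with the small, reactive 2-[bis(2,2,2-trifluoroethoxy)phosphoryl]propanoic acid (carbodiimide, 4-(dimethylamino)pyridine, CH2Cl2) to give the phosphonopropanoate ester F4. A Still–Gennari olefination of F4 with acetaldehyde (KN(SiMe3)2, 18-crown-6, THF, −78 °C) then builds the (Z)-alkene on the substrate and gives 28.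

**Further compounds**

F1 | step 9 | methyl ketone analogue of 13 (acetyl in place of the ester) | C=C[C@H](C)[C@]1(C(C)=O)OC(C)(C)O[C@H]1[C@H](O)[C@H](C#C[Si](C)(C)C)C=C
F2 | step 9 | methyl ketone analogue of 14 (acetyl in place of the ester) | CC(=O)[C@@]12OC(C)(C)O[C@H]1[C@H](O)[C@H](C#C[Si](C)(C)C)C=C[C@@H]2C
F3 | step 9 | O4-desilyl analogue of 19 | C[C@H](O)CC(=O)[C@@]12OC(C)(C)O[C@H]1[C@H](O)[C@H](C#C[Si](C)(C)C)C=C[C@@H]2C
F4 | step 14 | O5 2-[bis(2,2,2-trifluoroethoxy)phosphoryl]propanoate of 25 (both epimers at the phosphonate carbon) | CC(C(=O)O[C@H]1[C@@H]2OC(=O)[C@H](C)[C@@H]2CC[C@H](C)[C@@]1(O)C(=O)C[C@H](C)O[Si](c1ccccc1)(c1ccccc1)C(C)(C)C)P(=O)(OCC(F)(F)F)OCC(F)(F)F
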